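**Retrosynthetic overview**
- 31 ⇐ hydride reduction and desilylation of trienylidene lactone 29 (lactone → C5‑OH/CH2OH diol, epoxide → C10 carbinol, Weinreb amide → enal); 29 ⇐ aldol condensation of ring‑A γ‑lactone 22 with dienal 26 (from 6‑methylhept‑5‑en‑2‑one and acrolein).
- Enal carbons ⇐ torquoselective ynolate olefination of C7 ketone 18, unmasked from the isopropenyl group of carvone.
- Ring A (formed second) ⇐ cathodic C5–C1 ketyl–nitrile cyclisation of epoxy aldehyde 10, then butenolide annulation and conjugate reduction (sets C1).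
- C10 ⇐ hydroxyl‑directed epoxidation; spiro carbon C4 and C6 ⇐ cuprate addition/cyanoethylation of dienoate 3; ring B (first) is the ring of (S)‑carvone, whose stereocentre relays all others.

Assumption: the given SMILES is taken as the full definition of CNP0246965.4, and compounds 1, 4, 5, 13, 19, 23 and 25 are taken as catalogue chemicals.

Atom labels used in names: ring A = C1 (bears the trienyl chain), C2, C3, C4 (spiro), C5 (CHOH); ring B = C4, C6 (bears the hydroxypropyl chain), C7 (enal carbon), C8, C9, C10 (methyl carbinol).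

**Step 1**
Reactants: 1 (S)-(+)-carvone
Product: 2 (3S)-6-methyl-3-(prop-1-en-2-yl)cyclohexa-1,5-dien-1-yl trifluoromethanesulfonate
Conditions: LiN(iPr)2, THF, −78 °C; then PhNTf2, −78 → 0 °C
Reagents that add atoms: N-phenylbis(trifluoromethanesulfonimide), O=S(=O)(N(c1ccccc1)S(=O)(=O)C(F)(F)F)C(F)(F)F
Why: Kinetic deprotonation at the α′‑CH2 (C6) and O‑sulfonylation of the cross‑conjugated dienolate (enol triflate formation) leave the carvone stereocentre (C7) untouched.

**Step 2**
Reactants: 2 (3S)-6-methyl-3-(prop-1-en-2-yl)cyclohexa-1,5-dien-1-yl trifluoromethanesulfonate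
Product: 3 methyl (3S)-6-methyl-3-(prop-1-en-2-yl)cyclohexa-1,5-diene-1-carboxylate
Conditions: Pd(OAc)2 (5 mol %), PPh3, CO (1 atm), MeOH, Et3N, DMF, 60 °C
Reagents that add atoms: carbon monoxide, [C-]#[O+]; methanol, CO
Why: Palladium‑catalysed alkoxycarbonylation of the alkenyl triflate (oxidative addition to zerovalent palladium, CO insertion, methanolysis) makes C4 the α‑carbon of an enoate whose β‑carbon is C6.

**Step 3**
Reactants: 3 methyl (3S)-6-methyl-3-(prop-1-en-2-yl)cyclohexa-1,5-diene-1-carboxylate; 4 (3-bromopropoxy)(tert-butyl)dimethylsilane; 5 acrylonitrile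
Product: 7 methyl (1R,2R,3S)-2-[3-(tert-butyldimethylsilyloxy)propyl]-1-(2-cyanoethyl)-6-methyl-3-(prop-1-en-2-yl)cyclohex-5-ene-1-carboxylate, via silyl ketene acetal 6 (not isolated)
Conditions: 4, Mg, THF; then CuBr·SMe2 (10 mol %), Me3SiCl, 3, −78 °C; then MeLi, 0 °C; then 5, −78 → −20 °C; aq. NH4Cl
Reagents that add atoms: none
Why: Copper‑catalysed conjugate addition of the Grignard reagent attacks C6 anti to the C7 isopropenyl group, and the lithium dienolate released from 6 adds to acrylonitrile at C4 anti to the new C6 chain (conjugate addition–enolate Michael trapping), which sets C6 and the quaternary C4 with the ester cis to the chain.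

**Step 4**
Reactants: 7 nitrile ester
Product: 8 3-[(1R,2R,3S)-2-[3-(tert-butyldimethylsilyloxy)propyl]-1-(hydroxymethyl)-6-methyl-3-(prop-1-en-2-yl)cyclohex-5-en-1-yl]propanenitrile
Conditions: LiBH4, MeOH (1 equiv), THF, 0 → 45 °C
Reagents that add atoms: none
Why: Chemoselective borohydride reduction of the ester in the presence of the nitrile unmasks the homoallylic primary alcohol that directs the next step, with no stereocentre touched.

**Step 5**
Reactants: 8 nitrile alcohol
Product: 9 epoxy alcohol (C9–C10 epoxide on the ring face of the CH2OH group)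
Conditions: VO(acac)2 (5 mol %), t-BuOOH, CH2Cl2, 0 → 23 °C
Reagents that add atoms: tert-butyl hydroperoxide, CC(C)(C)OO
Why: Hydroxyl‑directed epoxidation (Sharpless–Michaelson type) delivers oxygen from the vanadate ester of the C4 hydroxymethyl group to the face of the C9=C10 alkene on which it sits, so the C10–O bond forms cis to C5 while the remote isopropenyl group is left alone.

**Step 6**
Reactants: 9 epoxy alcohol
Product: 10 epoxy aldehyde (formyl group at C4 in place of CH2OH)
Conditions: PhI(OAc)2, TEMPO (10 mol %), CH2Cl2, 23 °C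
Reagents that add atoms: none
Why: Nitroxyl‑catalysed oxidation of the primary alcohol gives the non‑enolisable aldehyde without touching the epoxide or any stereocentre.

**Step 7**
Reactants: 10 epoxy aldehyde
Product: 12 spiro α-ketol (ring A closed; C1 ketone; C5–OH anti to the C10 oxygen), via hydroxy ketimine 11 (not isolated)
Conditions: divided cell, Sn cathode, Pt anode, Et4NOTs (0.3 M), i-PrOH, constant current, 3–4 F mol−1, 20 °C; then H2O, SiO2
Reagents that add atoms: water, O
Why: Proposed new method: cathodic one‑electron reduction of the non‑enolisable neopentyl aldehyde gives a ketyl radical anion that adds 5‑exo‑dig to the tethered nitrile, after which the iminyl radical is reduced and protonated by i‑PrOH and ketimine 11 hydrolyses to the α‑ketol; pinacol dimerisation is disfavoured by the quaternary C4, and the ketyl oxygen turns away from the epoxide oxygen and the crowded C10 so that C5–OH forms anti to the C10 oxygen; the closest known reaction is the Shono electroreductive cyclisation of γ‑ and δ‑cyano ketones to α‑hydroxy ketones, which has not been shown for aldehydes or for a β,γ‑epoxy carbonyl partner.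

**Step 8**
Reactants: 12 spiro α-ketol; 13 (triphenylphosphoranylidene)ketene
Product: 14 ring-A butenolide
Conditions: 13, toluene, 110 °C
Reagents that add atoms: none
Why: The Bestmann ylide acylates the C5 hydroxyl to an ester ylide that closes onto the C1 ketone by intramolecular Wittig olefination (butenolide annulation of an α‑ketol), leaving C5 unchanged.

**Step 9**
Reactants: 14 ring-A butenolide
Product: 15 cis-fused γ-lactone
Conditions: Cu(OAc)2·H2O (5 mol %), 1,2-bis(diphenylphosphino)benzene, (EtO)2MeSiH, t-BuOH, toluene, 23 °C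
Reagents that add atoms: none
Why: Copper hydride 1,4‑reduction delivers hydride to C1 on the face of the C5–H bond because only the cis‑fused bicyclic lactone can form, which fixes the C1 substituent cis to the C5 oxygen.

**Step 10**
Reactants: 15 cis-fused γ-lactone
Product: 18 keto lactone (C7 ketone), via methoxy hydroperoxide 16 (not isolated), via TEMPO ether 17 (not isolated)
Conditions: O3, MeOH/CH2Cl2, −78 °C; then FeSO4·7H2O, TEMPO, −78 → 23 °C; then mCPBA, 0 °C; product used crude
Reagents that add atoms: 2,2,6,6-tetramethylpiperidin-1-oxyl (TEMPO), CC1(C)CCCC(C)(C)N1[O]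
Why: Criegee ozonolysis of the only remaining alkene in methanol gives 16, divalent iron cleaves its O–O bond and β‑scission gives a C7 radical that TEMPO traps as 17, and peracid oxidation of the alkoxyamine gives the ketone (oxodealkenylation), removing the C7 stereocentre that is no longer needed.

**Step 11**
Reactants: 18 keto lactone; 19 ethyl 2,2-dibromopropanoate
Product: 20 (E)-acrylic acid (C7=C(CH3)CO2H; CO2H cis to C8)
Conditions: 19, t-BuLi (4 equiv), THF, −78 → 0 °C; then crude 18, −78 → 0 °C; aq. NaH2PO4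
Reagents that add atoms: none
Why: Shindo ynolate olefination proceeds by [2+2] addition of lithium prop‑1‑ynolate to the ketone and conrotatory 4π ring opening of the β‑lactone enolate, which turns the bulkier C6 outward so that the carboxylate ends trans to C6 and the methyl cis to C6.

**Step 12**
Reactants: 20 (E)-acrylic acid
Product: 22 Weinreb amide, via acid chloride 21 (not isolated)
Conditions: 1-chloro-N,N,2-trimethylprop-1-en-1-amine, CH2Cl2, 0 °C; then MeNH(OMe)·HCl, Et3N
Reagents that add atoms: N,O-dimethylhydroxylamine hydrochloride, CNOC.Cl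
Why: Neutral acid chloride formation (Ghosez reagent) and amidation install the latent aldehyde without touching the epoxide, the lactone or the alkene geometry.

**Step 13**
Reactants: 23 6-methylhept-5-en-2-one
Product: 24 6-methylhepta-1,5-dien-2-yl trifluoromethanesulfonate
Conditions: LiN(iPr)2, THF, −78 °C; then PhNTf2, −78 → 0 °C
Reagents that add atoms: N-phenylbis(trifluoromethanesulfonimide), O=S(=O)(N(c1ccccc1)S(=O)(=O)C(F)(F)F)C(F)(F)F
Why: Kinetic deprotonation of the methyl ketone at CH3 and O‑sulfonylation give the terminal enol triflate, the future 2‑substituted diene terminus.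

**Step 14**
Reactants: 24 6-methylhepta-1,5-dien-2-yl trifluoromethanesulfonate; 25 acrolein
Product: 26 (2E)-8-methyl-4-methylidenenona-2,7-dienal
Conditions: Pd(OAc)2 (5 mol %), NaHCO3, Bu4NCl, DMF, 40 °C
Reagents that add atoms: none
Why: Mizoroki–Heck coupling under Jeffery conditions gives the (E)‑dienal by syn insertion and syn β‑hydride elimination.

**Step 15**
Reactants: 22 Weinreb amide; 26 (2E)-8-methyl-4-methylidenenona-2,7-dienal
Product: 29 (E)-trienylidene lactone, via aldol adduct 27 (not isolated), via mesylate 28 (not isolated)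
Conditions: LiN(iPr)2, THF, −78 °C; 26; then MsCl, −78 → 0 °C; then DBU, 23 °C
Reagents that add atoms: none
Why: Aldol addition of the lactone enolate to the enal carbonyl, mesylation and E1cB elimination give the thermodynamically preferred (E)‑alkylidene lactone with the dienyl group trans to the lactone carbonyl, which is the geometry of the target C=C.

**Step 16**
Reactants: 29 (E)-trienylidene lactone
Product: 30 tert-butyldimethylsilyl ether of the target
Conditions: LiAlH4, THF, −20 → 23 °C; aq. KNaC4H4O6
Reagents that add atoms: none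
Why: One hydride reagent performs 1,2‑reduction of the alkylidene lactone to the C5‑OH/allylic CH2OH diol, SN2 opening of the epoxide at the secondary C9 (tertiary C10 alcohol with configuration retained) and reduction of the Weinreb amide to the chelated hemiaminal that releases the enal on work‑up.

**Step 17**
Reactants: 30 tert-butyldimethylsilyl ether of the target
Product: 31 CNP0246965.4 (target)
Conditions: Bu4NF, THF, 0 → 23 °C
Reagents that add atoms: none
Why: Fluoride cleavage of the primary silyl ether (desilylation) frees the last hydroxyl without affecting any stereocentre or alkene.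

**Compound list**

1 | (S)-(+)-carvone, (5S)-2-methyl-5-(prop-1-en-2-yl)cyclohex-2-en-1-one | CC1=CC[C@@H](CC1=O)C(C)=C | starting material
2 | (3S)-6-methyl-3-(prop-1-en-2-yl)cyclohexa-1,5-dien-1-yl trifluoromethanesulfonate | CC1=CC[C@@H](C=C1OS(=O)(=O)C(F)(F)F)C(C)=C | intermediate
3 | methyl (3S)-6-methyl-3-(prop-1-en-2-yl)cyclohexa-1,5-diene-1-carboxylate | CC1=CC[C@@H](C=C1C(=O)OC)C(C)=C | intermediate
4 | (3-bromopropoxy)(tert-butyl)dimethylsilane | BrCCCO[Si](C)(C)C(C)(C)C | starting material
5 | acrylonitrile | C=CC#N | starting material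
6 | methyl trimethylsilyl ketene acetal at C4 of the conjugate adduct (C6 silyloxypropyl chain trans to the C7 isopropenyl group; ketene acetal geometry undefined) | COC(O[Si](C)(C)C)=C1[C@H](CCCO[Si](C)(C)C(C)(C)C)[C@@H](C(C)=C)CC=C1C | intermediate
7 | methyl (1R,2R,3S)-2-[3-(tert-butyldimethylsilyloxy)propyl]-1-(2-cyanoethyl)-6-methyl-3-(prop-1-en-2-yl)cyclohex-5-ene-1-carboxylate (ester cis, cyanoethyl trans to the C6 chain; chain trans to isopropenyl) | N#CCC[C@]1([C@H](CCCO[Si](C)(C)C(C)(C)C)[C@@H](C(C)=C)CC=C1C)C(=O)OC | intermediate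
8 | 3-[(1R,2R,3S)-2-[3-(tert-butyldimethylsilyloxy)propyl]-1-(hydroxymethyl)-6-methyl-3-(prop-1-en-2-yl)cyclohex-5-en-1-yl]propanenitrile | N#CCC[C@]1([C@H](CCCO[Si](C)(C)C(C)(C)C)[C@@H](C(C)=C)CC=C1C)CO | intermediate
9 | epoxy alcohol: 8 with a C9–C10 epoxide cis to the CH2OH group (epoxide oxygen, CH2OH and C6 chain on one ring face; C10 methyl, cyanoethyl and isopropenyl on the other) | N#CCC[C@]1([C@H](CCCO[Si](C)(C)C(C)(C)C)[C@@H](C(C)=C)C[C@@H]2O[C@]12C)CO | intermediate
10 | epoxy aldehyde: 9 with formyl in place of CH2OH | N#CCC[C@]1([C@H](CCCO[Si](C)(C)C(C)(C)C)[C@@H](C(C)=C)C[C@@H]2O[C@]12C)C=O | intermediate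
11 | α-hydroxy ketimine: spiro[4.5]decane with C1=NH and C5–OH (stereocentres as in 12) | N=C1CC[C@]2([C@H](CCCO[Si](C)(C)C(C)(C)C)[C@@H](C(C)=C)C[C@@H]3O[C@]23C)[C@@H]1O | intermediate
12 | spiro α-ketol: ring A cyclopentanone (C1=O) with C5–OH on the ring-A face of C6, anti to the C10 oxygen; ring B with C9–C10 epoxide and C6 chain cis to C5, C7 isopropenyl trans to the C6 chain | O=C1CC[C@]2([C@H](CCCO[Si](C)(C)C(C)(C)C)[C@@H](C(C)=C)C[C@@H]3O[C@]23C)[C@@H]1O | intermediate
13 | (triphenylphosphoranylidene)ketene | O=C=C=P(c1ccccc1)(c1ccccc1)c1ccccc1 | starting material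
14 | butenolide: 2(5H)-furanone fused to ring A through C5 (ring oxygen) and C1 (C1=Cα double bond); other stereocentres as in 12 | O=C1C=C2CC[C@]3([C@H](CCCO[Si](C)(C)C(C)(C)C)[C@@H](C(C)=C)C[C@@H]4O[C@]34C)[C@@H]2O1 | intermediate
15 | cis-fused γ-lactone: C1–H and C5–H cis, lactone CH2 on C1 cis to the ring oxygen on C5; rest as in 12 | O=C1C[C@@H]2CC[C@]3([C@H](CCCO[Si](C)(C)C(C)(C)C)[C@@H](C(C)=C)C[C@@H]4O[C@]34C)[C@@H]2O1 | intermediate
16 | methoxy hydroperoxide: 15 with C(CH3)(OCH3)OOH at C7 in place of isopropenyl (peroxy carbon undefined) | O=C1C[C@@H]2CC[C@]3([C@H](CCCO[Si](C)(C)C(C)(C)C)[C@@H](C(C)(OC)OO)C[C@@H]4O[C@]34C)[C@@H]2O1 | intermediate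
17 | TEMPO ether: 15 with a 2,2,6,6-tetramethylpiperidin-1-yloxy group at C7 in place of isopropenyl (C7 epimers) | O=C1C[C@@H]2CC[C@]3([C@H](CCCO[Si](C)(C)C(C)(C)C)C(ON5C(C)(C)CCCC5(C)C)C[C@@H]4O[C@]34C)[C@@H]2O1 | intermediate
18 | keto lactone: 15 with C7 as ketone | O=C1C[C@@H]2CC[C@]3([C@H](CCCO[Si](C)(C)C(C)(C)C)C(=O)C[C@@H]4O[C@]34C)[C@@H]2O1 | intermediate
19 | ethyl 2,2-dibromopropanoate | CCOC(=O)C(C)(Br)Br | starting material
20 | (E)-acrylic acid: 18 with C7=C(CH3)CO2H, CO2H cis to C8 and CH3 cis to C6 | O=C1C[C@@H]2CC[C@]3([C@H](CCCO[Si](C)(C)C(C)(C)C)/C(=C(\C)C(O)=O)C[C@@H]4O[C@]34C)[C@@H]2O1 | intermediate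
21 | acid chloride of 20 | O=C1C[C@@H]2CC[C@]3([C@H](CCCO[Si](C)(C)C(C)(C)C)/C(=C(\C)C(Cl)=O)C[C@@H]4O[C@]34C)[C@@H]2O1 | intermediate
22 | N-methoxy-N-methylamide (Weinreb amide) of 20 | O=C1C[C@@H]2CC[C@]3([C@H](CCCO[Si](C)(C)C(C)(C)C)/C(=C(\C)C(=O)N(C)OC)C[C@@H]4O[C@]34C)[C@@H]2O1 | intermediate
23 | 6-methylhept-5-en-2-one | CC(=O)CCC=C(C)C | starting material
24 | 6-methylhepta-1,5-dien-2-yl trifluoromethanesulfonate | C=C(OS(=O)(=O)C(F)(F)F)CCC=C(C)C | intermediate
25 | acrolein (prop-2-enal) | C=CC=O | starting material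
26 | (2E)-8-methyl-4-methylidenenona-2,7-dienal | O=C/C=C/C(=C)CCC=C(C)C | intermediate
27 | aldol adduct: 22 with the lactone α-carbon bearing CH(OH)–CH=CH–C(=CH2)CH2CH2CH=C(CH3)2 (E alkene; two new centres undefined) | O=C1C(C(O)/C=C/C(=C)CCC=C(C)C)[C@@H]2CC[C@]3([C@H](CCCO[Si](C)(C)C(C)(C)C)/C(=C(\C)C(=O)N(C)OC)C[C@@H]4O[C@]34C)[C@@H]2O1 | intermediate
28 | methanesulfonate of 27 | O=C1C(C(OS(C)(=O)=O)/C=C/C(=C)CCC=C(C)C)[C@@H]2CC[C@]3([C@H](CCCO[Si](C)(C)C(C)(C)C)/C(=C(\C)C(=O)N(C)OC)C[C@@H]4O[C@]34C)[C@@H]2O1 | intermediate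
29 | (E)-trienylidene lactone: 22 with the lactone α-carbon doubly bonded to CH–CH=CH–C(=CH2)CH2CH2CH=C(CH3)2, dienyl group trans to the lactone carbonyl | O=C1/C(=C/C=C/C(=C)CCC=C(C)C)[C@@H]2CC[C@]3([C@H](CCCO[Si](C)(C)C(C)(C)C)/C(=C(\C)C(=O)N(C)OC)C[C@@H]4O[C@]34C)[C@@H]2O1 | intermediate
30 | 31 with the hydroxyl of the C6 side chain as tert-butyldimethylsilyl ether | C=C(/C=C/C=C(/CO)[C@@H]1CC[C@]2([C@H](CCCO[Si](C)(C)C(C)(C)C)/C(=C(\C)C=O)CC[C@]2(C)O)[C@@H]1O)CCC=C(C)C | intermediate
31 | CNP0246965.4 (1S,4S,5R,6R,10S in the labels used here; E at the three stereogenic C=C bonds) | C=C(/C=C/C=C(/CO)[C@@H]1CC[C@]2([C@H](CCCO)/C(=C(\C)C=O)CC[C@]2(C)O)[C@@H]1O)CCC=C(C)C | target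

**Step count and risks**

Total: 17 steps. Longest linear sequence: 15 steps (steps 1–12 and 15–17; steps 13–14 make dienal 26).

Most likely to fail:

Step 7 (the proposed cathodic ketyl–nitrile cyclisation). The aldehyde may simply be reduced to the alcohol, and the C5 selectivity rests on a steric and dipole argument. Fallback with known chemistry, setting out from 9: silylation (Et3SiCl, imidazole) gives the triethylsilyl ether F1. Reduction of the nitrile with iBu2AlH and hydrolysis gives the aldehyde F2. Swern oxidation, which converts a primary triethylsilyl ether directly into the aldehyde, gives the dialdehyde F3. A thiazolium-carbene-catalysed intramolecular benzoin reaction (acyl anion from the unhindered aldehyde adding to the neopentyl one) then comes back to the route at 12.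

Step 11 (ynolate olefination). Ketone 18 is a base-labile β,γ-epoxy ketone with an epimerisable C6, the lactone is a second electrophile, and the E geometry depends on torquoselectivity. Fallback, setting out from 18: addition of CH2=C(CH3)MgBr in the presence of CeCl3 (non-basic) gives the tertiary allylic alcohol F4. Babler–Dauben oxidative transposition with C5H5NH[CrO3Cl] gives the enal F5, whose geometrical isomers are separated. Oxidation with NaClO2 (Pinnick) comes back to the route at 20.

Step 16 (global reduction). The chelated hemiaminal must survive while the trisubstituted epoxide opens, and the dienyl allylic alkoxide must not be hydroaluminated. Fallback, setting out from 29: the single global reduction is replaced by two chemoselective reductions. LiBHEt3 (THF, 0 °C) opens the epoxide at C9 and reduces the lactone to give the triol amide F6. iBu2AlH (−78 °C) then reduces the amide to the aldehyde and comes back to the route at 30.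

**Further compounds**
F1 | step 7 | triethylsilyl ether of 9 | N#CCC[C@]1([C@H](CCCO[Si](C)(C)C(C)(C)C)[C@@H](C(C)=C)C[C@@H]2O[C@]12C)CO[Si](CC)(CC)CC
F2 | step 7 | aldehyde from the nitrile of F1 | O=CCC[C@]1([C@H](CCCO[Si](C)(C)C(C)(C)C)[C@@H](C(C)=C)C[C@@H]2O[C@]12C)CO[Si](CC)(CC)CC
F3 | step 7 | epoxy dialdehyde | O=CCC[C@]1([C@H](CCCO[Si](C)(C)C(C)(C)C)[C@@H](C(C)=C)C[C@@H]2O[C@]12C)C=O
F4 | step 11 | tertiary allylic alcohol (C7 carbinol bearing isopropenyl; C7 undefined) | O=C1C[C@@H]2CC[C@]3([C@H](CCCO[Si](C)(C)C(C)(C)C)C(O)(C(C)=C)C[C@@H]4O[C@]34C)[C@@H]2O1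
F5 | step 11 | (E)-enal of the lactone series | O=C1C[C@@H]2CC[C@]3([C@H](CCCO[Si](C)(C)C(C)(C)C)/C(=C(\C)C=O)C[C@@H]4O[C@]34C)[C@@H]2O1
F6 | step 16 | triol Weinreb amide | C=C(/C=C/C=C(/CO)[C@@H]1CC[C@]2([C@H](CCCO[Si](C)(C)C(C)(C)C)/C(=C(\C)C(=O)N(C)OC)CC[C@]2(C)O)[C@@H]1O)CCC=C(C)C
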